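The route rests on cutting the C3–C4 bond of the oxolane ring (O1, C2–C5). The feature used is that C3, with its CH2O arm C9, stands directly beside the fully substituted C4, which carries oxygen and the arylmethyl carbon C7'. A terminal C3–C9 oxirane is opened by Cp2TiCl to a C3 radical that attacks the benzyloxy-bearing carbon of a styrenyl enol ether. This single operation closes the ring 5-exo, makes C3–C4, sets C3 and C4 relative to C2 and uncovers the C9 hydroxyl. The precursor links, through the future O1, an enantiopure ArCH(OH)-oxirane and a (Z)-ArCH=C(OBn)CH2 unit. Both phenols are benzyl ethers.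

Key step: step 7

**Numbering.** O1, C2 (aryl), C3 (C9H2O arm), C4 (oxygen and C7'H2Ar), C5. The target is (2S,3R,4S). The C2 aryl group and the C4 oxygen lie on one face, C9 and C7' on the other.

**Stereochemical bookkeeping.**
- The aryl-bearing carbon keeps one spatial arrangement from the resolution to the target.
- It is called (S) in the allylic alcohol, (R) in the oxiranyl compounds and (S) again in the oxolanes. The label changes only because the CIP ranking of its neighbours changes.
- The D-(−)-tartrate catalyst is the one that epoxidises this enantiomer.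
- The key-step precursor and product, checked atom by atom and centre by centre, agree with the target and need no correction.

**Design points.**
- (a) A benzyl–titanium species at C7' would have the C4 benzyloxy group in the β-position and should expel it. The C7' radical is therefore ended by hydrogen-atom transfer from water-modified Cp2TiCl, not by a second reduction.
- (b) The O1–C5 bond is made under basic SN2 conditions and not with halophilic silver salts. Ionisation of the electron-rich allylic bromide would invite attack at its benzylic terminus.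
- (c) Benzyl alone protects both phenols and the C4 oxygen, so one neutral hydrogenolysis ends the route.

**Assumption.** The enol ether geometry is taken to have no bearing on the constitution of the product, because C7' ends as a CH2 group. The (Z)-isomer is drawn because the elimination should favour it.

Step 1
Reactants: 1 4-(benzyloxy)-3-methoxybenzaldehyde; 2 vinylmagnesium bromide
Product: 3 rac-1-[4-(benzyloxy)-3-methoxyphenyl]prop-2-en-1-ol
Conditions: 2 (1.2 equiv), THF, 0 °C; sat. aq. NH4Cl
Reagents that add atoms: none
Why: Grignard 1,2-addition to a non-enolisable aromatic aldehyde is dependable, the benzyl ether is inert, and the carbinol centre (future C2) is formed racemic on purpose because step 2 resolves it.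

Step 2
Reactants: 3 rac-1-[4-(benzyloxy)-3-methoxyphenyl]prop-2-en-1-ol
Product: 4 (R)-[4-(benzyloxy)-3-methoxyphenyl][(S)-oxiran-2-yl]methanol (erythro epoxy alcohol)
Conditions: Ti(OiPr)4 (0.15 equiv), D-(−)-diisopropyl tartrate (0.18 equiv), tBuOOH (0.45 equiv, decane), 4 Å MS, CH2Cl2, −20 °C
Reagents that add atoms: tert-butyl hydroperoxide, CC(C)(C)OO
Why: Sharpless kinetic resolution, in which the Ti–D-(−)-tartrate catalyst epoxidises the (S)-allylic alcohol much faster than its mirror image and gives the erythro epoxy alcohol, so that substoichiometric oxidant fixes the future C2 by reagent control, while the oxirane centre, also set by the catalyst, is erased again in step 7.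

Step 3
Reactants: 5 methyl 2-(benzyloxy)acetate; 1 4-(benzyloxy)-3-methoxybenzaldehyde
Product: 7 methyl (Z)-2-(benzyloxy)-3-[4-(benzyloxy)-3-methoxyphenyl]prop-2-enoate, via β-acetoxy ester 6 (not isolated)
Conditions: LiN(iPr)2, THF, −78 °C; 1; Ac2O, −78 → 0 °C; DBU, rt
Reagents that add atoms: acetic anhydride, CC(=O)OC(C)=O (acetyl group of 6 only, lost again on the way to 7)
Why: Aldol addition of the ester enolate, O-acetylation of the aldolate in the flask and E1cB elimination with DBU add up to an aldol condensation, and the reversible carbanion stage should let the alkene settle as the less strained (Z)-isomer with the aryl group trans to the ester.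

Step 4
Reactants: 7 methyl (Z)-2-(benzyloxy)-3-[4-(benzyloxy)-3-methoxyphenyl]prop-2-enoate
Product: 8 (Z)-2-(benzyloxy)-3-[4-(benzyloxy)-3-methoxyphenyl]prop-2-en-1-ol
Conditions: iBu2AlH (2.3 equiv), CH2Cl2, −78 °C; aq. potassium sodium tartrate
Reagents that add atoms: none
Why: 1,2-Reduction of a conjugated ester with iBu2AlH at low temperature gives the allylic alcohol without touching the alkene geometry or the benzyl ethers, and the non-acidic work-up spares the enol ether.

Step 5
Reactants: 8 (Z)-2-(benzyloxy)-3-[4-(benzyloxy)-3-methoxyphenyl]prop-2-en-1-ol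
Product: 9 1-(benzyloxy)-4-[(Z)-2-(benzyloxy)-3-bromoprop-1-en-1-yl]-2-methoxybenzene
Conditions: CBr4, PPh3, 2,6-lutidine (0.2 equiv), CH2Cl2, −20 °C; filtration through basic Al2O3, used at once
Reagents that add atoms: carbon tetrabromide, BrC(Br)(Br)Br
Why: In the Appel reaction bromide displaces the alkoxyphosphonium group by SN2 at the primary allylic carbon under nearly neutral conditions, the lutidine buffer guards the acid-labile enol ether, and immediate use avoids decay of the labile bromide.

Step 6
Reactants: 4 (R)-[4-(benzyloxy)-3-methoxyphenyl][(S)-oxiran-2-yl]methanol; 9 1-(benzyloxy)-4-[(Z)-2-(benzyloxy)-3-bromoprop-1-en-1-yl]-2-methoxybenzene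
Product: 10 (S)-2-[(R)-{[(Z)-2-(benzyloxy)-3-(4-(benzyloxy)-3-methoxyphenyl)allyl]oxy}(4-(benzyloxy)-3-methoxyphenyl)methyl]oxirane (epoxy enol ether)
Conditions: 4, 9 (1.3 equiv), Bu4NI (0.1 equiv), THF, −20 °C; NaH (1.2 equiv) added last; → 0 °C
Reagents that add atoms: none
Why: This is a Williamson ether synthesis by SN2 at the primary allylic bromide, in which adding NaH last in an aprotic solvent at low temperature lets the alkoxide be trapped as it forms, which should hold back Payne rearrangement, and no stereocentre is touched because only the O–H bond of 4 reacts.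

Step 7
Reactants: 10 (S)-2-[(R)-{[(Z)-2-(benzyloxy)-3-(4-(benzyloxy)-3-methoxyphenyl)allyl]oxy}(4-(benzyloxy)-3-methoxyphenyl)methyl]oxirane
Product: 11 [(2S,3R,4S)-4-(benzyloxy)-4-[4-(benzyloxy)-3-methoxybenzyl]-2-[4-(benzyloxy)-3-methoxyphenyl]oxolan-3-yl]methanol (tri-O-benzylolivil with free C9–OH)
Conditions: Cp2TiCl2 (2.5 equiv), Mn dust (8 equiv), degassed THF, rt (gives Cp2TiCl); then 10, H2O (20 equiv), 2,4,6-collidine (3 equiv), THF (20 mM), rt; aq. NaH2PO4
Reagents that add atoms: none
Why: Proposed new method: Cp2TiCl (trivalent titanium, made from Cp2TiCl2 and Mn) transfers one electron to the terminal oxirane and breaks its C3–O bond, which leaves the more substituted secondary radical at C3 and a titanium alkoxide at C9; the radical adds to C4 of the enol ether, and the resulting benzylic C7' radical is quenched by hydrogen-atom transfer from the aqua complex Cp2TiCl(OH2). The closest known reaction type is the Nugent–RajanBabu epoxide-opening radical cyclisation of oxiranyl carbinol cinnamyl ethers to 2-aryl-3-(hydroxymethyl)-4-benzyloxolanes, and the new element is an acceptor carbon that already carries an alkoxy group and becomes fully substituted. The oxolane (O1, C2, C3, C4, C5) closes 5-exo-trig, which should beat 6-endo attack at C7' because only the exo mode produces an aryl-stabilised radical and because the short C–O bonds of the tether favour the five-membered transition state. C3 is controlled by C2, whose aryl group sits pseudo-equatorial in a Beckwith–Houk chair-like transition state and sends the bulky CH2OTi arm to the opposite face, and C4 is controlled in the same transition state, in which the exocyclic C7' lies on the side of C9 (the usual 1,5-cis preference), so that the benzyloxy group ends on the aryl face. The step needs ring closure to outrun hydrogen transfer to, or titanium capture of, the C3 radical, which the activated styrene acceptor and working at about 20 mM should secure, and it needs the C7' radical not to be reduced to a benzyl–titanium species, which would expel the β-benzyloxy group, a path that excess water and the crowding next to the new quaternary C4 should close. The oxirane centre is erased at the planar C3 radical, so that only the C2 configuration of 10 matters.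

Step 8
Reactants: 11 [(2S,3R,4S)-4-(benzyloxy)-4-[4-(benzyloxy)-3-methoxybenzyl]-2-[4-(benzyloxy)-3-methoxyphenyl]oxolan-3-yl]methanol
Product: 12 [(2S,3R,4S)-4-(benzyloxy)-4-[4-(benzyloxy)-3-methoxybenzyl]-2-[4-(benzyloxy)-3-methoxyphenyl]oxolan-3-yl]methyl acetate
Conditions: Ac2O, pyridine, DMAP (cat.), CH2Cl2, 0 °C → rt
Reagents that add atoms: acetic anhydride, CC(=O)OC(C)=O
Why: DMAP-catalysed O-acetylation meets only one free hydroxyl group, the primary C9–OH, since every other oxygen is an ether.

Step 9
Reactants: 12 [(2S,3R,4S)-4-(benzyloxy)-4-[4-(benzyloxy)-3-methoxybenzyl]-2-[4-(benzyloxy)-3-methoxyphenyl]oxolan-3-yl]methyl acetate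
Product: 13 olivil monoacetate, [(2S,3R,4S)-4-hydroxy-4-(4-hydroxy-3-methoxybenzyl)-2-(4-hydroxy-3-methoxyphenyl)oxolan-3-yl]methyl acetate
Conditions: H2 (1 atm), 10% Pd/C, EtOAc–EtOH, rt, stopped at full conversion; acid-free isolation
Reagents that add atoms: none
Why: Heterogeneous hydrogenolysis cleaves the three O–CH2Ph bonds (two aryl benzyl ethers and the tertiary alkyl benzyl ether at C4) under neutral conditions that leave the acetate and all three stereocentres alone, prompt termination spares the benzylic C2–O1 bond, and exclusion of acid prevents Friedel–Crafts ring closure of the product to the cycloolivil skeleton.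

Compound list
1 | 4-(benzyloxy)-3-methoxybenzaldehyde (O-benzylvanillin) | COc1cc(C=O)ccc1OCc1ccccc1 | starting material
2 | vinylmagnesium bromide | C=C[Mg]Br | starting material
3 | rac-1-[4-(benzyloxy)-3-methoxyphenyl]prop-2-en-1-ol | C=CC(O)c1ccc(OCc2ccccc2)c(OC)c1 | intermediate
4 | (R)-[4-(benzyloxy)-3-methoxyphenyl][(S)-oxiran-2-yl]methanol | O[C@H](c1ccc(OCc2ccccc2)c(OC)c1)[C@@H]1CO1 | intermediate
5 | methyl 2-(benzyloxy)acetate | COC(=O)COCc1ccccc1 | starting material
6 | methyl 3-acetoxy-2-(benzyloxy)-3-[4-(benzyloxy)-3-methoxyphenyl]propanoate (racemic mixture of diastereomers, not isolated) | COC(=O)C(OCc1ccccc1)C(OC(C)=O)c1ccc(OCc2ccccc2)c(OC)c1 | intermediate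
7 | methyl (Z)-2-(benzyloxy)-3-[4-(benzyloxy)-3-methoxyphenyl]prop-2-enoate | COC(=O)/C(OCc1ccccc1)=C/c1ccc(OCc2ccccc2)c(OC)c1 | intermediate
8 | (Z)-2-(benzyloxy)-3-[4-(benzyloxy)-3-methoxyphenyl]prop-2-en-1-ol | OC/C(OCc1ccccc1)=C/c1ccc(OCc2ccccc2)c(OC)c1 | intermediate
9 | 1-(benzyloxy)-4-[(Z)-2-(benzyloxy)-3-bromoprop-1-en-1-yl]-2-methoxybenzene | BrC/C(OCc1ccccc1)=C/c1ccc(OCc2ccccc2)c(OC)c1 | intermediate
10 | (S)-2-[(R)-{[(Z)-2-(benzyloxy)-3-(4-(benzyloxy)-3-methoxyphenyl)allyl]oxy}(4-(benzyloxy)-3-methoxyphenyl)methyl]oxirane | COc1cc(/C=C(OCc2ccccc2)/CO[C@H](c2ccc(OCc3ccccc3)c(OC)c2)[C@@H]2CO2)ccc1OCc1ccccc1 | intermediate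
11 | [(2S,3R,4S)-4-(benzyloxy)-4-[4-(benzyloxy)-3-methoxybenzyl]-2-[4-(benzyloxy)-3-methoxyphenyl]oxolan-3-yl]methanol | COc1cc(C[C@@]2(OCc3ccccc3)CO[C@H](c3ccc(OCc4ccccc4)c(OC)c3)[C@H]2CO)ccc1OCc1ccccc1 | intermediate
12 | [(2S,3R,4S)-4-(benzyloxy)-4-[4-(benzyloxy)-3-methoxybenzyl]-2-[4-(benzyloxy)-3-methoxyphenyl]oxolan-3-yl]methyl acetate | COc1cc(C[C@@]2(OCc3ccccc3)CO[C@H](c3ccc(OCc4ccccc4)c(OC)c3)[C@H]2COC(C)=O)ccc1OCc1ccccc1 | intermediate
13 | olivil monoacetate | COc1cc(C[C@@]2(O)CO[C@H](c3ccc(O)c(OC)c3)[C@H]2COC(C)=O)ccc1O | target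

Total step count: 9. Longest linear sequence: 7 steps (steps 3 to 9, from 1 and 5). The epoxy alcohol branch (steps 1 and 2) joins at step 6.

Steps most likely to fail

1. **Step 7** (carries the label Proposed new method).
   - **What may go wrong:** Addition of the C3 radical to the hindered, electron-rich C4 may be too slow. Premature hydrogen transfer, deoxygenation of the oxirane, 6-endo closure or poor facial selectivity at C4 could then take over. Over-reduction at C7' followed by loss of benzyloxide is the other exit.
   - **Fallback:** It uses known chemistry, sets out from 4 and comes back to the route at 13. Commercial 4-iodo-2-methoxyphenol is benzylated (BnBr, K2CO3, DMF) to 1-(benzyloxy)-4-iodo-2-methoxybenzene F1. Compound 4 is alkylated with propargyl bromide (NaH, THF, 0 °C) to the propargyl ether F2. Sonogashira coupling of F2 and F1 (PdCl2(PPh3)2, CuI, Et3N, rt) gives the 3-arylpropargyl ether F3. Cp2TiCl (Cp2TiCl2, Mn, THF) then brings about the well-established 5-exo-dig epoxide-opening cyclisation onto the aryl alkyne. This should give the 4-arylmethylidene oxolane methanol F4, with C9 trans to the C2 aryl group and an alkene geometry that does not matter. Acetylation (Ac2O, pyridine) gives the acetate F5. Dimethyldioxirane in acetone at low temperature should epoxidise the exocyclic alkene from the face opposite the neighbouring C9 arm, giving the spiro-epoxide F6 with the C4 oxygen on the aryl face. H2 over Pd/C cleaves the benzylic C7'–O bond of that epoxide together with both phenolic benzyl ethers and leads straight to 13.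

2. **Step 6.**
   - **What may go wrong:** Payne rearrangement of the alkoxide before alkylation, ionisation of the electron-rich allylic bromide with attack at its benzylic terminus, or decay of the bromide during handling.
   - **Fallback:** It sets out from 8 and 4, bypasses 9 and comes back at 10. Compound 8 is acetylated (Ac2O, pyridine) to the allylic acetate F7. Compound 4 is converted with Et2Zn (0.5 equiv, THF) into the zinc alkoxide F8. F8 and F7 are coupled with Pd(OAc)2 and 2-(di-tert-butylphosphino)biphenyl in THF at rt. This is a Tsuji–Trost-type allylic etherification through a π-allyl complex of divalent palladium, attacked at the unsubstituted terminus. It needs neither a halide nor a strongly basic alkoxide.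

3. **Step 9.**
   - **What may go wrong:** Sluggish cleavage of the hindered tertiary benzyl ether, so that long exposure brings reductive opening of the benzylic C2–O1 bond once the para-phenol is free.
   - **Fallback:** It sets out from 12 and comes back at 13 by a change of protecting groups. A short hydrogenolysis (Pd/C, EtOAc) removes only the two aryl benzyl ethers and gives the 4-O-benzyl bisphenol F9. Ac2O and pyridine cap both phenols to give the 4-O-benzyl triacetate F10. Its less electron-rich aryl groups, which cannot form a quinone methide, should make the ring ether much less prone to cleavage. Prolonged hydrogenolysis over Pd(OH)2/C then removes the tertiary benzyl ether to give the olivil triacetate F11. Pyrrolidine (2.2 equiv, CH2Cl2, 0 °C) cleaves the two aryl acetates by chemoselective aminolysis, leaving the primary alkyl acetate, and gives 13.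

Further compounds
F1 | step 7 | 1-(benzyloxy)-4-iodo-2-methoxybenzene | COc1cc(I)ccc1OCc1ccccc1
F2 | step 7 | (S)-2-[(R)-(4-(benzyloxy)-3-methoxyphenyl)(prop-2-yn-1-yloxy)methyl]oxirane | C#CCO[C@H](c1ccc(OCc2ccccc2)c(OC)c1)[C@@H]1CO1
F3 | step 7 | (S)-2-[(R)-(4-(benzyloxy)-3-methoxyphenyl){[3-(4-(benzyloxy)-3-methoxyphenyl)prop-2-yn-1-yl]oxy}methyl]oxirane | COc1cc(C#CCO[C@H](c2ccc(OCc3ccccc3)c(OC)c2)[C@@H]2CO2)ccc1OCc1ccccc1
F4 | step 7 | [(2S,3R)-2-[4-(benzyloxy)-3-methoxyphenyl]-4-[4-(benzyloxy)-3-methoxybenzylidene]oxolan-3-yl]methanol (alkene geometry open) | COc1cc(C=C2CO[C@H](c3ccc(OCc4ccccc4)c(OC)c3)[C@H]2CO)ccc1OCc1ccccc1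
F5 | step 7 | [(2S,3R)-2-[4-(benzyloxy)-3-methoxyphenyl]-4-[4-(benzyloxy)-3-methoxybenzylidene]oxolan-3-yl]methyl acetate | COc1cc(C=C2CO[C@H](c3ccc(OCc4ccccc4)c(OC)c3)[C@H]2COC(C)=O)ccc1OCc1ccccc1
F6 | step 7 | spiro-epoxide of F5 (C4–C7' oxirane, C4 oxygen on the aryl face, C7' configuration open) | COc1cc(C2O[C@@]23CO[C@H](c4ccc(OCc5ccccc5)c(OC)c4)[C@H]3COC(C)=O)ccc1OCc1ccccc1
F7 | step 6 | (Z)-2-(benzyloxy)-3-[4-(benzyloxy)-3-methoxyphenyl]prop-2-en-1-yl acetate | CC(=O)OC/C(OCc1ccccc1)=C/c1ccc(OCc2ccccc2)c(OC)c1
F8 | step 6 | zinc bis-alkoxide of 4 | [Zn+2].[O-][C@H](c1ccc(OCc2ccccc2)c(OC)c1)[C@@H]1CO1.[O-][C@H](c1ccc(OCc2ccccc2)c(OC)c1)[C@@H]1CO1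
F9 | step 9 | [(2S,3R,4S)-4-(benzyloxy)-4-(4-hydroxy-3-methoxybenzyl)-2-(4-hydroxy-3-methoxyphenyl)oxolan-3-yl]methyl acetate | COc1cc(C[C@@]2(OCc3ccccc3)CO[C@H](c3ccc(O)c(OC)c3)[C@H]2COC(C)=O)ccc1O
F10 | step 9 | [(2S,3R,4S)-4-(4-acetoxy-3-methoxybenzyl)-2-(4-acetoxy-3-methoxyphenyl)-4-(benzyloxy)oxolan-3-yl]methyl acetate | COc1cc(C[C@@]2(OCc3ccccc3)CO[C@H](c3ccc(OC(C)=O)c(OC)c3)[C@H]2COC(C)=O)ccc1OC(C)=O
F11 | step 9 | [(2S,3R,4S)-4-(4-acetoxy-3-methoxybenzyl)-2-(4-acetoxy-3-methoxyphenyl)-4-hydroxyoxolan-3-yl]methyl acetate | COc1cc(C[C@@]2(O)CO[C@H](c3ccc(OC(C)=O)c(OC)c3)[C@H]2COC(C)=O)ccc1OC(C)=O
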